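**Plan**

1. Cembrane numbering is used: C1 bears the isopropyl group, C4 the CO2Me (C18), C7 is the ketone carbon, C8 the O-bearing quaternary carbon (methyl C19), C11=C12 the lactone alkene, C20 the lactone carbonyl. Retrosynthesis: the C7 ketone is traced to a C7 alcohol, then O–C8 and C20–C12 are cut together. This removes the O–C(=O) bridge of the seven-membered lactone as one molecule of CO2 and leaves a 14-membered carbocycle with a C12 alkenyl–boron bond and a trans-7,8-epoxide.
2. Enabling feature: C12 (sp2, nucleophilic as alkenyl–copper) and C8 (tertiary, next to the C7 oxygen, electrophilic as epoxide carbon) are 1,5-related through C11=C12–C10–C9 inside the 14-membered ring. The new carboxyl sits cis to C10, so its oxygen can reach the backside of C8 and close the seven-membered ring, while the epoxide oxygen stays on C7 for the ketone.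
3. The carbocycle is cut at C3=C4 (intramolecular Z-selective Still–Gennari olefination, remote from the lactone site) and at C12–C13 (trans-selective Negishi coupling of a 1,1-dibromoalkene). This gives a west fragment (C4–C12, compound 14) and an east fragment (C13–C3, compound 22).
4. Forward order: west fragment, east fragment, Negishi union, closure of the 14-membered ring, borylation, CO2 stitching to the seven-membered lactone, oxidation to the ketone.
5. Stereochemistry: the single stereocentre (8S) comes from the catalyst-controlled Shi epoxidation (8R) and inversion at C8 in the key step; C7 is a temporary centre. Alkene geometries come from the Johnson–Claisen chair (7E, later erased), syn-carbocupration (1E), the Negishi coupling (C12 substituent cis to C10) and the Still–Gennari olefination (3Z).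

Key step: step 16

Remark: aldehyde 1, phosphonate 12 and bromoalkyne 15 are taken as purchasable; no other assumption is needed.

**Route**

Step 1
Reactants: 1 3-[(tert-butyldimethylsilyl)oxy]propanal; 2 isopropenylmagnesium bromide
Product: 3 5-[(tert-butyldimethylsilyl)oxy]-2-methylpent-1-en-3-ol (racemic)
Conditions: THF, −78 → 0 °C; then sat. aq. NH4Cl
Reagents that add atoms: none
Why: Grignard 1,2-addition of the alkenylmagnesium reagent to the aldehyde should give the secondary allylic alcohol, whose configuration is irrelevant because the carbinol carbon becomes sp2 in step 2.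

Step 2
Reactants: 3 5-[(tert-butyldimethylsilyl)oxy]-2-methylpent-1-en-3-ol; 4 triethyl orthoacetate
Product: 6 ethyl (4E)-7-[(tert-butyldimethylsilyl)oxy]-4-methylhept-4-enoate, via ketene acetal 5 (not isolated)
Conditions: MeC(OEt)3 (5 equiv), EtCO2H (cat.), 140 °C, EtOH distilled off
Reagents that add atoms: none
Why: Johnson–Claisen rearrangement of the mixed ketene acetal through a chair transition state with the silyloxyethyl chain equatorial should form the C9–C10 bond and the E-trisubstituted alkene (future C7=C8).

Step 3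
Reactants: 6 ethyl (4E)-7-[(tert-butyldimethylsilyl)oxy]-4-methylhept-4-enoate
Product: 7 (4E)-7-[(tert-butyldimethylsilyl)oxy]-4-methylhept-4-enal
Conditions: i-Bu2AlH (1.1 equiv), CH2Cl2, −78 °C; then aq. KNa tartrate
Reagents that add atoms: none
Why: half-reduction of the ester with i-Bu2AlH at low temperature should stop at the aluminium hemiacetal, which gives the aldehyde on work-up (DIBAL reduction).

Step 4
Reactants: 7 (4E)-7-[(tert-butyldimethylsilyl)oxy]-4-methylhept-4-enal; 8 carbon tetrabromide
Product: 9 tert-butyl{[(3E)-8,8-dibromo-4-methylocta-3,7-dien-1-yl]oxy}dimethylsilane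
Conditions: CBr4 (2 equiv), PPh3 (4 equiv), Et3N (1 equiv), CH2Cl2, 0 °C
Reagents that add atoms: none
Why: Ramirez dibromo-olefination of the aldehyde by Ph3P=CBr2 should install the future C12 as a gem-dibromoalkene, with Et3N buffering HBr so that the silyl ether survives.

Step 5
Reactants: 9 tert-butyl{[(3E)-8,8-dibromo-4-methylocta-3,7-dien-1-yl]oxy}dimethylsilane
Product: 10 (5E)-1,1,8-tribromo-5-methylocta-1,5-diene
Conditions: Ph3PBr2 (1.3 equiv), CH2Cl2, 0 → 23 °C
Reagents that add atoms: dibromotriphenylphosphorane Ph3PBr2, BrP(Br)(c1ccccc1)(c1ccccc1)c1ccccc1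
Why: the primary silyl ether should be converted directly into the bromide through an alkoxyphosphonium bromide and SN2 displacement (Appel-type silyl ether to bromide exchange), which saves a separate deprotection.

Step 6
Reactants: 10 (5E)-1,1,8-tribromo-5-methylocta-1,5-diene
Product: 11 (2R,3R)-3-(2-bromoethyl)-2-(4,4-dibromobut-3-en-1-yl)-2-methyloxirane
Conditions: D-fructose-derived Shi ketone (0.3 equiv), KHSO5 (as 2KHSO5·KHSO4·K2SO4), K2CO3, Bu4NHSO4 (cat.), MeCN/CH2(OMe)2/aq. Na2B4O7–Na2EDTA buffer, 0 °C
Reagents that add atoms: potassium peroxymonosulfate KHSO5, [K+].[O-]S(=O)(=O)OO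
Why: in the Shi epoxidation the chiral dioxirane should attack only the electron-rich E-trisubstituted alkene (the gem-dibromoalkene is inert) through the spiro transition state, which for this olefin class should give the (R,R)-epoxide, i.e. the future (7R,8R) centres.

Step 7
Reactants: 11 (2R,3R)-3-(2-bromoethyl)-2-(4,4-dibromobut-3-en-1-yl)-2-methyloxirane; 12 methyl [bis(2,2,2-trifluoroethoxy)phosphoryl]acetate
Product: 14 methyl 2-[bis(2,2,2-trifluoroethoxy)phosphoryl]-4-[(2R,3R)-3-(4,4-dibromobut-3-en-1-yl)-3-methyloxiran-2-yl]butanoate (mixture of C2 epimers), via sodium phosphonoacetate 13 (not isolated)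
Conditions: 12 (2.5 equiv), NaH (2.4 equiv), DMF, 0 °C; then 11, NaI (cat.), 50 °C
Reagents that add atoms: none
Why: iodide-assisted SN2 C-alkylation of the soft phosphonoacetate anion by the primary bromide should leave the trisubstituted epoxide and the dibromoalkene untouched, and the new phosphonate-bearing carbon is an epimer mixture that becomes sp2 in step 14.

Step 8
Reactants: 15 4-bromobut-1-yne; 16 methyl chloroformate
Product: 18 methyl 5-bromopent-2-ynoate, via lithium acetylide 17 (not isolated)
Conditions: n-BuLi (1.0 equiv), THF, −78 °C; then ClCO2Me, −78 → −20 °C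
Reagents that add atoms: none
Why: deprotonation of the terminal alkyne is much faster than bromine–lithium exchange at −78 °C, and acylation of the acetylide by the chloroformate should give the ynoate.

Step 9
Reactants: 18 methyl 5-bromopent-2-ynoate; 19 isopropylmagnesium chloride
Product: 20 methyl (2E)-5-bromo-3-(propan-2-yl)pent-2-enoate
Conditions: i-PrMgCl (1.2 equiv), CuI (1.2 equiv), THF, −40 °C; then 18, −78 °C; sat. aq. NH4Cl at −78 °C
Reagents that add atoms: none
Why: syn-carbocupration of the ynoate and protonation at −78 °C, before the alkenylcopper can isomerise through the allenoate, should place the ester cis to the bromoethyl arm, which is the future 1E geometry.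

Step 10
Reactants: 20 methyl (2E)-5-bromo-3-(propan-2-yl)pent-2-enoate
Product: 21 (2E)-5-bromo-3-(propan-2-yl)pent-2-en-1-ol
Conditions: i-Bu2AlH (2.2 equiv), CH2Cl2, −78 °C; then aq. KNa tartrate
Reagents that add atoms: none
Why: 1,2-reduction of the unsaturated ester by i-Bu2AlH should give the allylic alcohol without touching the alkene geometry or the primary bromide (DIBAL reduction).

Step 11
Reactants: 21 (2E)-5-bromo-3-(propan-2-yl)pent-2-en-1-ol
Product: 22 {[(2E)-5-bromo-3-(propan-2-yl)pent-2-en-1-yl]oxy}trimethylsilane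
Conditions: Me3SiCl (1.2 equiv), Et3N (1.5 equiv), CH2Cl2, 0 °C
Reagents that add atoms: chlorotrimethylsilane, C[Si](C)(C)Cl
Why: silylation masks the hydroxyl for the zinc insertion, and the trimethylsilyl group is chosen because it is lost in the work-up of step 12 (silyl ether protection).

Step 12
Reactants: 14 methyl 2-[bis(2,2,2-trifluoroethoxy)phosphoryl]-4-[(2R,3R)-3-(4,4-dibromobut-3-en-1-yl)-3-methyloxiran-2-yl]butanoate; 22 {[(2E)-5-bromo-3-(propan-2-yl)pent-2-en-1-yl]oxy}trimethylsilane
Product: 25 methyl 2-[bis(2,2,2-trifluoroethoxy)phosphoryl]-4-{(2R,3R)-3-[(3Z,7E)-4-bromo-9-hydroxy-7-(propan-2-yl)nona-3,7-dien-1-yl]-3-methyloxiran-2-yl}butanoate (mixture of C2 epimers), via organozinc bromide 23 (not isolated), via trimethylsilyl ether 24 (not isolated)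
Conditions: 22 (1.8 equiv), Zn dust (activated with BrCH2CH2Br and Me3SiCl), LiCl, THF, 50 °C, solution decanted from excess Zn; then 14, PdCl2(DPEphos) (5 mol%), THF/DMF, 0 → 23 °C; then 0.5 M aq. citric acid, THF, 0 °C
Reagents that add atoms: none
Why: in this Negishi coupling zerovalent palladium should add selectively to the C–Br bond trans to the alkyl chain of the 1,1-dibromoalkene, so the alkyl group enters trans and the remaining bromine is cis to C10 (Z), while the weakly basic alkylzinc should tolerate the phosphonoacetate C–H and the epoxide and dilute acid then cleaves the silyl ether.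

Step 13
Reactants: 25 the allylic alcohol from step 12
Product: 26 methyl 2-[bis(2,2,2-trifluoroethoxy)phosphoryl]-4-{(2R,3R)-3-[(3Z,7E)-4-bromo-9-oxo-7-(propan-2-yl)nona-3,7-dien-1-yl]-3-methyloxiran-2-yl}butanoate (mixture of C2 epimers)
Conditions: activated MnO2 (20 equiv), CH2Cl2, 23 °C
Reagents that add atoms: none
Why: MnO2 should oxidise only the allylic alcohol, giving the E-enal without affecting the epoxide, the phosphonate or the alkenyl bromide (allylic oxidation).

Step 14
Reactants: 26 the phosphonate enal from step 13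
Product: 27 methyl (1E,3Z,7R,8R,11Z)-12-bromo-7,8-epoxy-20-norcembra-1,3,11-trien-18-oate (14-membered carbocycle; Br on C12 cis to C10)
Conditions: slow addition of 26 to KN(SiMe3)2 (1.05 equiv) and 18-crown-6 (5 equiv) in THF (final 1 mM), −78 → −20 °C
Reagents that add atoms: none
Why: in this intramolecular Still–Gennari (Horner–Wadsworth–Emmons) olefination the trifluoroethyl phosphonate with a dissociated potassium counter-ion should eliminate fast from the kinetic adduct, placing CO2Me cis to C2 (3Z) while high dilution favours closure of the 14-membered ring at a site remote from the epoxide.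

Step 15
Reactants: 27 the macrocyclic alkenyl bromide from step 14
Product: 28 methyl (1E,3Z,7R,8R,11E)-12-(5,5-dimethyl-1,3,2-dioxaborinan-2-yl)-7,8-epoxy-20-norcembra-1,3,11-trien-18-oate (boron on C12 cis to C10)
Conditions: bis(neopentyl glycolato)diboron (1.5 equiv), PdCl2(dppf) (5 mol%), KOAc (3 equiv), 1,4-dioxane, 80 °C
Reagents that add atoms: bis(neopentyl glycolato)diboron, CC1(C)COB(OC1)B1OCC(C)(C)CO1
Why: in the Miyaura borylation, oxidative addition of zerovalent palladium to the alkenyl bromide, acetate-assisted transmetalation with the diboron reagent and reductive elimination should exchange bromine for boron with retention of the alkene geometry.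

Step 16
Reactants: 28 the macrocyclic alkenyl boronate from step 15; 29 carbon dioxide
Product: 32 methyl (1E,3Z,7R,8S,11Z)-7-hydroxy-20-oxo-8,20-epoxycembra-1,3,11-trien-18-oate (7-hydroxy seven-membered lactone), via potassium carboxylate 30 (not isolated), via epoxy acid 31 (not isolated)
Conditions: (IPr)CuCl (10 mol%; IPr = 1,3-bis(2,6-diisopropylphenyl)imidazol-2-ylidene), KOt-Bu (1.1 equiv), CO2 (1 atm), THF, 70 °C; then 0 °C, CH2Cl2, (±)-camphor-10-sulfonic acid (2.5 equiv), 0 → 23 °C
Reagents that add atoms: none
Why: Proposed new method: the copper alkoxide formed from (IPr)CuCl and KOt-Bu transmetalates the alkenyl boronate with retention, CO2 inserts into the Cu–C12 bond to give carboxylate 30 (C20–C12 bond), and after acidification the acid 31 opens the protonated epoxide at C8 (O–C8 bond), so that one CO2 molecule becomes the O–C(=O) bridge. The closest known reaction types are the carboxylation of alkenylboronic esters with CO2 under monovalent-copper catalysis and the acid-promoted lactonisation of epoxy acids; what is new is their relay in one flask onto a tertiary epoxide carbon to close an ε-lactone across a macrocycle. The seven-membered lactone closes 7-exo-tet, the 14-membered ring being already in place. The C8 stereocentre is controlled by the epoxide set in step 6: backside (SN2-like) attack inverts (8R) to (8S), while C7 keeps its configuration and is erased in step 17. The step needs attack at C8 and not at C7 (8-endo) and C–O bond formation faster than hydride shift or cation scrambling; the tertiary carbon carries the larger positive charge in the protonated epoxide, the carboxyl is locked cis to C10 on the C11=C12 bond so that only four atoms separate it from C8, and the conjugated acid and dienoate are too electron-poor to act as competing π-nucleophiles.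

Step 17
Reactants: 32 the 7-hydroxy lactone from step 16
Product: 33 ketoemblide, methyl (1E,3Z,8S,11Z)-7,20-dioxo-8,20-epoxycembra-1,3,11-trien-18-oate
Conditions: Dess–Martin periodinane (1.5 equiv), NaHCO3, CH2Cl2, 23 °C
Reagents that add atoms: none
Why: Dess–Martin oxidation of the secondary alcohol should give the α-acyloxy ketone under buffered conditions that cannot epimerise C8, which has no hydrogen.

**Compound list**

1 | 3-[(tert-butyldimethylsilyl)oxy]propanal | CC(C)(C)[Si](C)(C)OCCC=O | starting material
2 | isopropenylmagnesium bromide | CC(=C)[Mg]Br | starting material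
3 | 5-[(tert-butyldimethylsilyl)oxy]-2-methylpent-1-en-3-ol (racemic) | C=C(C)C(O)CCO[Si](C)(C)C(C)(C)C | intermediate
4 | triethyl orthoacetate | CCOC(C)(OCC)OCC | starting material
5 | ketene acetal, tert-butyl({3-[(1-ethoxyethenyl)oxy]-4-methylpent-4-en-1-yl}oxy)dimethylsilane (not isolated) | C=C(OCC)OC(CCO[Si](C)(C)C(C)(C)C)C(C)=C | intermediate
6 | ethyl (4E)-7-[(tert-butyldimethylsilyl)oxy]-4-methylhept-4-enoate | CCOC(=O)CC/C(C)=C/CCO[Si](C)(C)C(C)(C)C | intermediate
7 | (4E)-7-[(tert-butyldimethylsilyl)oxy]-4-methylhept-4-enal | O=CCC/C(C)=C/CCO[Si](C)(C)C(C)(C)C | intermediate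
8 | carbon tetrabromide | BrC(Br)(Br)Br | starting material
9 | tert-butyl{[(3E)-8,8-dibromo-4-methylocta-3,7-dien-1-yl]oxy}dimethylsilane | BrC(Br)=CCC/C(C)=C/CCO[Si](C)(C)C(C)(C)C | intermediate
10 | (5E)-1,1,8-tribromo-5-methylocta-1,5-diene | BrC(Br)=CCC/C(C)=C/CCBr | intermediate
11 | (2R,3R)-3-(2-bromoethyl)-2-(4,4-dibromobut-3-en-1-yl)-2-methyloxirane | BrCC[C@H]1O[C@]1(C)CCC=C(Br)Br | intermediate
12 | methyl [bis(2,2,2-trifluoroethoxy)phosphoryl]acetate | COC(=O)CP(=O)(OCC(F)(F)F)OCC(F)(F)F | starting material
13 | sodium salt of 12 (not isolated) | [Na+].COC(=O)[CH-]P(=O)(OCC(F)(F)F)OCC(F)(F)F | intermediate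
14 | methyl 2-[bis(2,2,2-trifluoroethoxy)phosphoryl]-4-[(2R,3R)-3-(4,4-dibromobut-3-en-1-yl)-3-methyloxiran-2-yl]butanoate (C2 epimers) | COC(=O)C(CC[C@H]1O[C@]1(C)CCC=C(Br)Br)P(=O)(OCC(F)(F)F)OCC(F)(F)F | intermediate
15 | 4-bromobut-1-yne | C#CCCBr | starting material
16 | methyl chloroformate | COC(=O)Cl | starting material
17 | lithium 4-bromobut-1-yn-1-ide (not isolated) | [Li]C#CCCBr | intermediate
18 | methyl 5-bromopent-2-ynoate | COC(=O)C#CCCBr | intermediate
19 | isopropylmagnesium chloride | CC(C)[Mg]Cl | starting material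
20 | methyl (2E)-5-bromo-3-(propan-2-yl)pent-2-enoate | COC(=O)/C=C(\CCBr)C(C)C | intermediate
21 | (2E)-5-bromo-3-(propan-2-yl)pent-2-en-1-ol | OC/C=C(\CCBr)C(C)C | intermediate
22 | {[(2E)-5-bromo-3-(propan-2-yl)pent-2-en-1-yl]oxy}trimethylsilane | C[Si](C)(C)OC/C=C(\CCBr)C(C)C | intermediate
23 | bromo{(3E)-3-(propan-2-yl)-5-[(trimethylsilyl)oxy]pent-3-en-1-yl}zinc (not isolated) | C[Si](C)(C)OC/C=C(\CC[Zn]Br)C(C)C | intermediate
24 | trimethylsilyl ether of 25 (not isolated) | COC(=O)C(CC[C@H]1O[C@]1(C)CC/C=C(Br)/CC/C(C(C)C)=C\CO[Si](C)(C)C)P(=O)(OCC(F)(F)F)OCC(F)(F)F | intermediate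
25 | methyl 2-[bis(2,2,2-trifluoroethoxy)phosphoryl]-4-{(2R,3R)-3-[(3Z,7E)-4-bromo-9-hydroxy-7-(propan-2-yl)nona-3,7-dien-1-yl]-3-methyloxiran-2-yl}butanoate (C2 epimers) | COC(=O)C(CC[C@H]1O[C@]1(C)CC/C=C(Br)/CC/C(C(C)C)=C\CO)P(=O)(OCC(F)(F)F)OCC(F)(F)F | intermediate
26 | methyl 2-[bis(2,2,2-trifluoroethoxy)phosphoryl]-4-{(2R,3R)-3-[(3Z,7E)-4-bromo-9-oxo-7-(propan-2-yl)nona-3,7-dien-1-yl]-3-methyloxiran-2-yl}butanoate (C2 epimers) | COC(=O)C(CC[C@H]1O[C@]1(C)CC/C=C(Br)/CC/C(C(C)C)=C\C=O)P(=O)(OCC(F)(F)F)OCC(F)(F)F | intermediate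
27 | methyl (1E,3Z,7R,8R,11Z)-12-bromo-7,8-epoxy-20-norcembra-1,3,11-trien-18-oate | COC(=O)/C1=C\C=C(\C(C)C)CC/C(Br)=C/CC[C@@]2(C)O[C@@H]2CC1 | intermediate
28 | methyl (1E,3Z,7R,8R,11E)-12-(5,5-dimethyl-1,3,2-dioxaborinan-2-yl)-7,8-epoxy-20-norcembra-1,3,11-trien-18-oate | COC(=O)/C1=C\C=C(\C(C)C)CC/C(B3OCC(C)(C)CO3)=C/CC[C@@]2(C)O[C@@H]2CC1 | intermediate
29 | carbon dioxide | O=C=O | starting material
30 | potassium (1E,3Z,7R,8R,11Z)-7,8-epoxy-18-methoxy-18-oxocembra-1,3,11-trien-20-oate (not isolated) | COC(=O)/C1=C\C=C(\C(C)C)CC/C(C(=O)[O-])=C/CC[C@@]2(C)O[C@@H]2CC1.[K+] | intermediate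
31 | (1E,3Z,7R,8R,11Z)-7,8-epoxy-18-methoxy-18-oxocembra-1,3,11-trien-20-oic acid (not isolated) | COC(=O)/C1=C\C=C(\C(C)C)CC/C(C(=O)O)=C/CC[C@@]2(C)O[C@@H]2CC1 | intermediate
32 | methyl (1E,3Z,7R,8S,11Z)-7-hydroxy-20-oxo-8,20-epoxycembra-1,3,11-trien-18-oate | COC(=O)/C1=C\C=C(\C(C)C)CCC2=CCC[C@](C)(OC2=O)[C@H](O)CC1 | intermediate
33 | ketoemblide | COC(=O)/C1=C\C=C(\C(C)C)CCC2=CCC[C@](C)(OC2=O)C(=O)CC1 | target

**Totals and risks**

Total step count: 17. Longest linear sequence: 13 steps (steps 1–7, then 12–17); the east branch (steps 8–11) joins at step 12.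

Most likely to fail, step 16: after carboxylation the acid-triggered closure may lose to hydride shift in the opened epoxide, to 8-endo attack at C7, or to partial loss of configuration through an open tertiary cation; protodeboronation may also outrun CO2 insertion. The fallback uses known chemistry and forms the C8–O bond before the carbonyl carbon is introduced. It sets out from bromide 27, whose epoxide is hydrolysed under acid catalysis (HClO4 cat., THF/H2O, 0 °C), water entering at the tertiary carbon with inversion to give methyl (1E,3Z,7R,8S,11Z)-12-bromo-7,8-dihydroxy-20-norcembra-1,3,11-trien-18-oate F1. Palladium-catalysed carbonylative lactonisation of the alkenyl bromide with the tertiary hydroxyl (Pd(OAc)2, dppf, CO 1 atm, K2CO3, DMF, 80 °C) then forms C12–C20 and C20–O and comes back to the route at 32.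

Second, step 14: the ring closure may give oligomers, or the Z-selectivity may erode when the olefination is forced to be intramolecular. The fallback makes the C3=C4 bond between fragments and closes the ring at C12–C13 instead. It sets out from alcohol 21, which is oxidised with MnO2 to (2E)-5-bromo-3-(propan-2-yl)pent-2-enal F2. Intermolecular Still–Gennari olefination of F2 with phosphonate 14 (KN(SiMe3)2, 18-crown-6, THF, −78 °C) should give methyl (2Z,4E)-7-bromo-2-{2-[(2R,3R)-3-(4,4-dibromobut-3-en-1-yl)-3-methyloxiran-2-yl]ethyl}-5-(propan-2-yl)hepta-2,4-dienoate F3. Zinc insertion into its primary bromide (Zn, LiCl, THF) gives the alkylzinc bromide F4, which is cyclised by the trans-selective Negishi coupling under high dilution (PdCl2(DPEphos), THF/DMF); this comes back at 27.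

Third, step 12: the alkylzinc may be protonated by the acidic phosphonoacetate C–H, or a second substitution at the remaining C–Br bond may compete. The fallback changes the order of union so that the electrophile has no acidic site. It sets out from epoxy tribromide 11, which is coupled with zinc reagent 23 (made from 22) under the same palladium catalysis to give (2R,3R)-3-(2-bromoethyl)-2-{(3Z,7E)-4-bromo-7-(propan-2-yl)-9-[(trimethylsilyl)oxy]nona-3,7-dien-1-yl}-2-methyloxirane F5. Sodium phosphonoacetate 13 is then alkylated with the primary bromide of F5 (DMF, NaI cat., 50 °C) to give 24, and the acid work-up returns the sequence to the route at 25.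

Further compounds
F1 | step 16 | methyl (1E,3Z,7R,8S,11Z)-12-bromo-7,8-dihydroxy-20-norcembra-1,3,11-trien-18-oate | COC(=O)/C1=C\C=C(\C(C)C)CC/C(Br)=C/CC[C@](C)(O)[C@H](O)CC1
F2 | step 14 | (2E)-5-bromo-3-(propan-2-yl)pent-2-enal | O=C/C=C(\CCBr)C(C)C
F3 | step 14 | methyl (2Z,4E)-7-bromo-2-{2-[(2R,3R)-3-(4,4-dibromobut-3-en-1-yl)-3-methyloxiran-2-yl]ethyl}-5-(propan-2-yl)hepta-2,4-dienoate | COC(=O)/C(CC[C@H]1O[C@]1(C)CCC=C(Br)Br)=C\C=C(\C(C)C)CCBr
F4 | step 14 | alkylzinc bromide derived from F3 | COC(=O)/C(CC[C@H]1O[C@]1(C)CCC=C(Br)Br)=C\C=C(\C(C)C)CC[Zn]Br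
F5 | step 12 | (2R,3R)-3-(2-bromoethyl)-2-{(3Z,7E)-4-bromo-7-(propan-2-yl)-9-[(trimethylsilyl)oxy]nona-3,7-dien-1-yl}-2-methyloxirane | BrCC[C@H]1O[C@]1(C)CC/C=C(Br)/CC/C(C(C)C)=C\CO[Si](C)(C)C
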